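**Retrosynthetic overview**
1. The target 22 comes from chroman benzil 21 by dehydrogenation of C3–C4. Compound 21 comes from chromanol 16 and 4-methoxyphenylglyoxal by forming the C6–Cα bond ortho to C5–OH, then oxidising the carbinol.
2. The route rests on the benzene ring C4a–C5–C6–C7–C8–C8a. C5–OH and C8–OMe are para, with C8a (bearing O1) and C4a (bearing C4) between them. This is the pattern of a pyran-fused 4-methoxy-4-vinylcyclobutenone in which the ketone carbon becomes C5, the ring alkene C4a=C8a, the quaternary carbon C8 and the vinyl group C7 and C6.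
3. Chromanol 16 comes from cyclobutenone 13 by thermal 4π opening and 6π closure. Compound 13 comes from fused dione 10 by vinyl addition and O-methylation.
4. Dione 10 comes from diisopropyl squarate 4 and a 3-methyl-3-silyloxybutyl Grignard reagent, followed by pyran closure through alkoxy exchange.
5. Ring order: cyclobutene (bought as squarate), then pyran, then benzene; the anisyl ring is bought.

Key step: step 7

Assumption: the target is achiral, so the carbinol centres of 12, 13 and 20 are carried as racemates and are erased in steps 7 and 9.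

**Step 1**
Reactants: 1 ethyl 3-bromopropanoate
Product: 2 4-bromo-2-methylbutan-2-ol
Conditions: MeMgBr (2.2 equiv), Et2O, 0 °C to rt; aq. NH4Cl
Reagents that add atoms: methylmagnesium bromide C[Mg]Br
Why: Double Grignard addition to the ester should give the tertiary alcohol, the primary bromide being inert to MeMgBr at this temperature.

**Step 2**
Reactants: 2 4-bromo-2-methylbutan-2-ol
Product: 3 [(4-bromo-2-methylbutan-2-yl)oxy]triethylsilane
Conditions: TESOTf, 2,6-lutidine, CH2Cl2, 0 °C
Reagents that add atoms: triethylsilyl triflate CC[Si](CC)(CC)OS(=O)(=O)C(F)(F)F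
Why: O-silylation with a silyl triflate and a hindered base is reliable for tertiary alcohols, and the TES ether masks the hydroxyl for Grignard formation.

**Step 3**
Reactants: 3 [(4-bromo-2-methylbutan-2-yl)oxy]triethylsilane, 4 diisopropyl squarate
Product: 8 3-[3-methyl-3-(triethylsilyloxy)butyl]-4-(propan-2-yloxy)cyclobut-3-ene-1,2-dione, via Grignard reagent 5 (not isolated), via bromomagnesium alkoxide adduct 6 (not isolated), via tertiary trifluoroacetate 7 (not isolated)
Conditions: Mg, THF, 40 °C; add to 4, THF, −78 °C; TFAA, −78 °C; aq. NaHCO3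
Reagents that add atoms: water O
Why: The γ-silyloxy Grignard reagent has no β-leaving group and should add 1,2 to one squarate carbonyl; trifluoroacetylation of the adduct then triggers ionisation and hydrolysis with loss of isopropanol (the standard squarate-to-cyclobutenedione 1,2-addition/rearrangement), under conditions that spare the TES ether.

**Step 4**
Reactants: 8 3-[3-methyl-3-(triethylsilyloxy)butyl]-4-(propan-2-yloxy)cyclobut-3-ene-1,2-dione
Product: 10 3,3-dimethyl-2-oxabicyclo[4.2.0]oct-1(6)-ene-7,8-dione, via hydroxy dione 9 (not isolated)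
Conditions: HF·pyridine, THF, 0 °C to rt; then CSA (10 mol%), PhMe, 50 °C, N2 sweep
Reagents that add atoms: none
Why: Fluoride desilylation frees the tertiary alcohol, which should displace isopropanol at the alkoxy-bearing ring carbon by acid-catalysed addition–elimination (vinylogous transesterification, 6-endo-trig), helped by the gem-dimethyl effect and by removal of isopropanol.

**Step 5**
Reactants: 10 3,3-dimethyl-2-oxabicyclo[4.2.0]oct-1(6)-ene-7,8-dione, 11 vinylmagnesium bromide
Product: 12 racemic 8-ethenyl-8-hydroxy-3,3-dimethyl-2-oxabicyclo[4.2.0]oct-1(6)-en-7-one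
Conditions: THF, −78 °C; aq. NH4Cl
Reagents that add atoms: none
Why: Grignard 1,2-addition should go to the C8 carbonyl, the more electrophilic one because C7 is deactivated as the vinylogous ester carbonyl of O2; the quaternary centre forms as a racemate and is erased in step 7.

**Step 6**
Reactants: 12 racemic 8-ethenyl-8-hydroxy-3,3-dimethyl-2-oxabicyclo[4.2.0]oct-1(6)-en-7-one
Product: 13 racemic 8-ethenyl-8-methoxy-3,3-dimethyl-2-oxabicyclo[4.2.0]oct-1(6)-en-7-one
Conditions: MeI, Ag2O, 4 Å MS, MeCN, rt, dark
Reagents that add atoms: iodomethane CI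
Why: Purdie methylation etherifies the tertiary carbinol without a free alkoxide, which avoids base-induced cleavage of the 4-hydroxycyclobutenone; the stereocentre is untouched.

**Step 7**
Reactants: 13 racemic 8-ethenyl-8-methoxy-3,3-dimethyl-2-oxabicyclo[4.2.0]oct-1(6)-en-7-one
Product: 16 8-methoxy-2,2-dimethylchroman-5-ol, via dienylketene 14 (not isolated), via cyclohexadienone tautomer 15 (not isolated)
Conditions: degassed PhMe, 110 °C
Reagents that add atoms: none
Why: Heating should open the cyclobutenone by conrotatory 4π cleavage of the C7–C8 bond to dienylketene 14, whose ketene carbon then bonds to the vinyl terminus in a thermal disrotatory 6π electrocyclisation to cyclohexa-2,4-dienone 15, and enolisation gives the arene. This is the Moore rearrangement of 4-alkenyl-4-alkoxycyclobutenones to hydroquinone monoethers, driven by release of four-membered ring strain and by aromatisation. The benzene ring closes in the 6π electrocyclic mode, the fused pyran holding the ketene and the enol ether double bond s-cis. No stereocentre is created; the racemic quaternary carbon becomes C8 of the arene. The step needs outward rotation of the methoxy group so that the vinyl group turns toward the ketene (Z-dienylketene), which the donor oxygen substituent secures by its known torquoselectivity. The oxygens are placed by the substrate: the ketone oxygen becomes the free C5–OH and the methylated carbinol oxygen becomes C8–OMe.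

**Step 8**
Reactants: 16 8-methoxy-2,2-dimethylchroman-5-ol, 17 4-methoxyphenylglyoxal hydrate
Product: 20 racemic 2-hydroxy-2-(5-hydroxy-8-methoxy-2,2-dimethylchroman-6-yl)-1-(4-methoxyphenyl)ethan-1-one, via anhydrous 4-methoxyphenylglyoxal 18 (not isolated), via bromomagnesium phenoxide 19 (not isolated)
Conditions: 17, PhMe, Dean–Stark; 16, EtMgBr, Et2O then PhMe, 0 °C to rt; aq. NH4Cl
Reagents that add atoms: none
Why: In this magnesium phenoxide-directed ortho-hydroxyalkylation (Casiraghi reaction) the phenoxide should bind the aldehyde carbonyl of the glyoxal and deliver it through a six-membered chelate to C6, the only free ortho carbon and also para to O1; the carbinol centre is racemic and is oxidised in step 9.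

**Step 9**
Reactants: 20 racemic 2-hydroxy-2-(5-hydroxy-8-methoxy-2,2-dimethylchroman-6-yl)-1-(4-methoxyphenyl)ethan-1-one
Product: 21 1-(5-hydroxy-8-methoxy-2,2-dimethylchroman-6-yl)-2-(4-methoxyphenyl)ethane-1,2-dione
Conditions: activated MnO2, CH2Cl2, rt
Reagents that add atoms: none
Why: MnO2 oxidises benzylic α-keto carbinols (benzoin to benzil) under neutral conditions and tolerates free phenols, as in the oxidation of salicyl alcohols to salicylaldehydes.

**Step 10**
Reactants: 21 1-(5-hydroxy-8-methoxy-2,2-dimethylchroman-6-yl)-2-(4-methoxyphenyl)ethane-1,2-dione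
Product: 22 dielsianone, 1-(5-hydroxy-8-methoxy-2,2-dimethyl-2H-chromen-6-yl)-2-(4-methoxyphenyl)ethane-1,2-dione
Conditions: DDQ, 1,4-dioxane, reflux
Reagents that add atoms: none
Why: DDQ should abstract hydride from benzylic C4, the cation being stabilised by O1 and the C5 oxygen, and loss of a C3 proton gives the 2H-chromene; the chelated, acyl-deactivated phenol should resist quinone formation, as in the standard dehydrogenation of 6-acyl-5-hydroxy-2,2-dimethylchromans.

**Compound list**
1 | ethyl 3-bromopropanoate | CCOC(=O)CCBr | starting material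
2 | 4-bromo-2-methylbutan-2-ol | CC(C)(O)CCBr | intermediate
3 | [(4-bromo-2-methylbutan-2-yl)oxy]triethylsilane | CC[Si](CC)(CC)OC(C)(C)CCBr | intermediate
4 | diisopropyl squarate | CC(C)OC1=C(OC(C)C)C(=O)C1=O | starting material
5 | [3-methyl-3-(triethylsilyloxy)butyl]magnesium bromide | CC[Si](CC)(CC)OC(C)(C)CC[Mg]Br | intermediate (not isolated)
6 | bromomagnesium alkoxide of 4-hydroxy-4-[3-methyl-3-(triethylsilyloxy)butyl]-2,3-di(propan-2-yloxy)cyclobut-2-en-1-one | CC(C)OC1=C(OC(C)C)C(CCC(C)(C)O[Si](CC)(CC)CC)(O[Mg]Br)C1=O | intermediate (not isolated)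
7 | 1-[3-methyl-3-(triethylsilyloxy)butyl]-4-oxo-2,3-di(propan-2-yloxy)cyclobut-2-en-1-yl trifluoroacetate | CC(C)OC1=C(OC(C)C)C(CCC(C)(C)O[Si](CC)(CC)CC)(OC(=O)C(F)(F)F)C1=O | intermediate (not isolated)
8 | 3-[3-methyl-3-(triethylsilyloxy)butyl]-4-(propan-2-yloxy)cyclobut-3-ene-1,2-dione | CC(C)OC1=C(CCC(C)(C)O[Si](CC)(CC)CC)C(=O)C1=O | intermediate
9 | 3-(3-hydroxy-3-methylbutyl)-4-(propan-2-yloxy)cyclobut-3-ene-1,2-dione | CC(C)OC1=C(CCC(C)(C)O)C(=O)C1=O | intermediate (not isolated)
10 | 3,3-dimethyl-2-oxabicyclo[4.2.0]oct-1(6)-ene-7,8-dione | O=C1C(=O)C2=C1OC(C)(C)CC2 | intermediate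
11 | vinylmagnesium bromide | C=C[Mg]Br | starting material
12 | racemic 8-ethenyl-8-hydroxy-3,3-dimethyl-2-oxabicyclo[4.2.0]oct-1(6)-en-7-one | OC1(C=C)C(=O)C2=C1OC(C)(C)CC2 | intermediate
13 | racemic 8-ethenyl-8-methoxy-3,3-dimethyl-2-oxabicyclo[4.2.0]oct-1(6)-en-7-one | COC1(C=C)C(=O)C2=C1OC(C)(C)CC2 | intermediate
14 | (Z)-dienylketene, 2-[3-(1-methoxyprop-2-en-1-ylidene)-6,6-dimethyloxan-4-ylidene]ethen-1-one skeleton with ketene on the ring carbon next to the enol ether | C=C/C(OC)=C1/OC(C)(C)CCC1=C=O | intermediate (not isolated)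
15 | 8-methoxy-2,2-dimethyl-3,4-dihydro-2H-chromen-5(6H)-one | COC1=CCC(=O)C2=C1OC(C)(C)CC2 | intermediate (not isolated)
16 | 8-methoxy-2,2-dimethylchroman-5-ol | COc1ccc(O)c2CCC(C)(C)Oc12 | intermediate
17 | 4-methoxyphenylglyoxal hydrate | COc1ccc(C(=O)C(O)O)cc1 | starting material
18 | 4-methoxyphenylglyoxal | COc1ccc(C(=O)C=O)cc1 | intermediate (not isolated)
19 | bromomagnesium 8-methoxy-2,2-dimethylchroman-5-olate | COc1ccc(O[Mg]Br)c2CCC(C)(C)Oc12 | intermediate (not isolated)
20 | racemic 2-hydroxy-2-(5-hydroxy-8-methoxy-2,2-dimethylchroman-6-yl)-1-(4-methoxyphenyl)ethan-1-one | COc1ccc(C(=O)C(O)c2cc(OC)c3c(c2O)CCC(C)(C)O3)cc1 | intermediate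
21 | 1-(5-hydroxy-8-methoxy-2,2-dimethylchroman-6-yl)-2-(4-methoxyphenyl)ethane-1,2-dione | COc1ccc(C(=O)C(=O)c2cc(OC)c3c(c2O)CCC(C)(C)O3)cc1 | intermediate
22 | dielsianone | COc1ccc(C(=O)C(=O)c2cc(OC)c3c(c2O)C=CC(C)(C)O3)cc1 | target

**Step count**
Total steps: 10. Longest linear sequence: 10 steps (1 to 22); compounds 4, 11 and 17 enter as bought materials.

**Steps most likely to fail**

Step 7. The fused cyclobutenone may open with poor torquoselectivity, or the strained bicyclic dienylketene may polymerise or be trapped before the 6π closure. The fallback moves the pyran closure behind the aromatisation, so the ring expansion runs on a monocyclic cyclobutenone. It sets out from 8 and returns at 16.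
- Vinylmagnesium bromide 11 is added to 8 at −78 °C to give racemic 4-ethenyl-4-hydroxy-2-[3-methyl-3-(triethylsilyloxy)butyl]-3-(propan-2-yloxy)cyclobut-2-en-1-one F5.
- MeI and Ag2O convert it into the methyl ether, racemic 4-ethenyl-4-methoxy-2-[3-methyl-3-(triethylsilyloxy)butyl]-3-(propan-2-yloxy)cyclobut-2-en-1-one F6.
- Thermolysis in toluene should give 4-methoxy-2-[3-methyl-3-(triethylsilyloxy)butyl]-3-(propan-2-yloxy)phenol F7.
- Ac2O and pyridine block the free phenol as 4-methoxy-2-[3-methyl-3-(triethylsilyloxy)butyl]-3-(propan-2-yloxy)phenyl acetate F8.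
- BCl3 in CH2Cl2 at −78 to 0 °C removes the isopropyl and silyl groups but not the methyl ether, and the freed phenol closes onto the tertiary carbinol carbon under the acidic conditions (catalytic TsOH in toluene if needed) to give 8-methoxy-2,2-dimethylchroman-5-yl acetate F9.
- K2CO3 in MeOH releases 16.

Step 4. The hindered tertiary alcohol may exchange with the isopropoxy group only slowly, while acid dehydrates the carbinol or traces of water hydrolyse the vinylogous ester. The fallback forms the C–O bond by adding an acidic enol to an alkene instead. It sets out from 4 and returns at 10.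
- Commercial 4-bromo-2-methylbut-1-ene and Mg give 3-methylbut-3-en-1-ylmagnesium bromide F1.
- Addition to 4 at −78 °C and NH4Cl quench give 4-hydroxy-4-(3-methylbut-3-en-1-yl)-2,3-di(propan-2-yloxy)cyclobut-2-en-1-one F2.
- Catalytic concentrated HCl in CH2Cl2 rearranges it to 3-(3-methylbut-3-en-1-yl)-4-(propan-2-yloxy)cyclobut-3-ene-1,2-dione F3.
- Aqueous HCl in THF hydrolyses the vinylogous ester to the semisquaric acid 3-hydroxy-4-(3-methylbut-3-en-1-yl)cyclobut-3-ene-1,2-dione F4.
- Catalytic TfOH in CH2Cl2 should add the acidic enol across the 1,1-disubstituted alkene in the Markovnikov sense, as in the cyclisation of o-prenylphenols to 2,2-dimethylchromans, to give 10.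

Step 8. The benzylic carbinol may react with a second phenoxide, the o-hydroxybenzoin may cyclise and dehydrate to a benzofuranone, and the electron-rich free phenol stays exposed to the oxidant of step 9. The fallback builds the two-carbon bridge at the ketone oxidation level. It sets out from 16 and returns at 21, replacing steps 8 and 9.
- Compound 16 is acylated at C6 with 4-methoxyphenylacetic acid in BF3·OEt2 at 80 °C (O-acylation and Fries shift) to give 1-(5-hydroxy-8-methoxy-2,2-dimethylchroman-6-yl)-2-(4-methoxyphenyl)ethan-1-one F10.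
- Riley oxidation of the doubly activated methylene with SeO2 in wet dioxane at reflux gives 21.

**Further compounds**
F1 | step 4 | 3-methylbut-3-en-1-ylmagnesium bromide | C=C(C)CC[Mg]Br
F2 | step 4 | 4-hydroxy-4-(3-methylbut-3-en-1-yl)-2,3-di(propan-2-yloxy)cyclobut-2-en-1-one | CC(C)OC1=C(OC(C)C)C(O)(CCC(C)=C)C1=O
F3 | step 4 | 3-(3-methylbut-3-en-1-yl)-4-(propan-2-yloxy)cyclobut-3-ene-1,2-dione | CC(C)OC1=C(CCC(C)=C)C(=O)C1=O
F4 | step 4 | 3-hydroxy-4-(3-methylbut-3-en-1-yl)cyclobut-3-ene-1,2-dione | OC1=C(CCC(C)=C)C(=O)C1=O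
F5 | step 7 | racemic 4-ethenyl-4-hydroxy-2-[3-methyl-3-(triethylsilyloxy)butyl]-3-(propan-2-yloxy)cyclobut-2-en-1-one | CC(C)OC1=C(CCC(C)(C)O[Si](CC)(CC)CC)C(=O)C1(O)C=C
F6 | step 7 | racemic 4-ethenyl-4-methoxy-2-[3-methyl-3-(triethylsilyloxy)butyl]-3-(propan-2-yloxy)cyclobut-2-en-1-one | CC(C)OC1=C(CCC(C)(C)O[Si](CC)(CC)CC)C(=O)C1(OC)C=C
F7 | step 7 | 4-methoxy-2-[3-methyl-3-(triethylsilyloxy)butyl]-3-(propan-2-yloxy)phenol | COc1ccc(O)c(CCC(C)(C)O[Si](CC)(CC)CC)c1OC(C)C
F8 | step 7 | 4-methoxy-2-[3-methyl-3-(triethylsilyloxy)butyl]-3-(propan-2-yloxy)phenyl acetate | COc1ccc(OC(C)=O)c(CCC(C)(C)O[Si](CC)(CC)CC)c1OC(C)C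
F9 | step 7 | 8-methoxy-2,2-dimethylchroman-5-yl acetate | COc1ccc(OC(C)=O)c2CCC(C)(C)Oc12
F10 | step 8 | 1-(5-hydroxy-8-methoxy-2,2-dimethylchroman-6-yl)-2-(4-methoxyphenyl)ethan-1-one | COc1ccc(CC(=O)c2cc(OC)c3c(c2O)CCC(C)(C)O3)cc1
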